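The rate constants are those of an exercise; the run is a simulation.

3.28 min: that relaxation half-life between target and isomer of the product is what I hand over with these flasks, set against a run of 8.0 min.

all flasks: starting material 0.20 M; enzyme 20 µM

|  | second substrate | time | remark |
|---|---|---|---|
| winter | 0.360 M | 8.0 min | a closed flask charged with all of it at once and left for 8.0 min |
| dusk | 0.360 M | 8.0 min | plug flow through a tube for 8.0 min, no back-mixing |
| autumn | 0.360 M (fed, over 6.40 min) | 8.0 min | all but second substrate at the start; second substrate goes in evenly over 6.40 min, the run ends at 8.0 min |
| spring | 0.360 M |  | one stirred flow tank at steady state, fed with the mixture as stated, mean residence time 8.0 min |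

    ternary complex → enzyme + target (k1 = 12000 min⁻¹)
    target ⇌ isomer of the product (K2 = 5.8, k2 = 0.18 min⁻¹)
    second substrate + starting complex ⇌ ternary complex (K3 = 1.4 M⁻¹, k3 = 1.8 × 10⁵ M⁻¹ min⁻¹)
    starting material + enzyme ⇌ starting complex (K4 = 4.8 M⁻¹, k4 = 22000 M⁻¹ min⁻¹)

- the stated concentrations are those of everything mixed, before any reaction; amounts are the same in each set-up
- the feed brings no volume worth counting
- run time (winter): 8.0 min

1. the set-up with the highest share of target in all that became target or isomer of the product, at the outlet or at the end ("none" if the first two lie within 2 percentage points) (winter / dusk / autumn / spring / none)
2. share of target in all that became target or isomer of the product, at the outlet or at the end, winter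
3. share of target in all that became target or isomer of the product, at the outlet or at the end, dusk
4. share of target in all that became target or isomer of the product, at the outlet or at the end, autumn
5. share of target in all that became target or isomer of the product, at the outlet or at the end, spring

1. What is in the flask. Starting material and second substrate pass through the enzyme to target, and target then turns into isomer of the product, and partly back.

2. What I carry. The ageing rate λ is the forward plus the backward rate constant of that isomerisation, 0.211 min⁻¹. The rest share s, target over target plus isomer at equilibrium, is 14.7%. In product of age a, the excess of the share over s falls as exp(−λa).

3. What you will find. The run holds 2.44 half-lives, so the age of the product matters. Product made evenly over 8.0 min would show 55.9%. I expect winter and dusk, which share one history, below that, with their making richest early. I expect autumn above it, with second substrate arriving until 6.40 min.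

4. The tank. In spring the outlet ages spread exponentially about the mean residence time τ, so the mean of exp(−λa) is one over one plus λτ. The rate of making drops out, and I reckon 46.4%.

5. What not to touch. Do not let a flask stand past its time, since the excess in product already made halves every 3.28 min.

The forecast names autumn, with winter 50.1%, dusk 50.1%, autumn 59.7% and spring 46.5%, holding that “the share depends on how late the target was made”.

The simulation gives winter 49.8%, dusk 49.8%, autumn 60.1% and spring 46.4%, so autumn is best. Winter lies below my even figure, autumn above it, and spring matches my tank reckoning.

Autumn has not come to rest at 8.0 min: its share of 60.1% reads as an effective age of 2.99 min, and starting material stands at 45.3%. The neighbour, autumn with 8.0 × 10⁻⁶ M of enzyme, shows 62.2%, an effective age of 2.78 min, with 73% of its starting material still there, unbound. Ten times the time in autumn adds 21.9 half-lives, and the share falls to 14.7%, against the rest share 14.7%: kinetic control has given way to thermodynamic control. Starting material, the limiting reagent, is down to 0% at 80.0 min, and second substrate stands at 44.4% of its charge.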